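If the catalyst's laps are short beside the run, a flask can be read from one clock, so we build that clock and read it at the end of each flask.

the same everywhere: starting material 25 mM; free catalyst 0.25 mM; time 6.0 h

| run | temperature |
|---|---|
| epsilon | 115 °C |
| gamma | 90 °C |
| beta | 65 °C |

    catalyst intermediate B → free catalyst + product (k1 = 70.1 h⁻¹, Ea1 = 105 kJ mol⁻¹)
    catalyst intermediate A → catalyst intermediate B (k2 = 76.4 h⁻¹, Ea2 = 111 kJ mol⁻¹)
    crystals ⇌ product, rate k3*(cs3 - [product]) while solid is left; crystals form when [product] > cs3 (cs3 = 0.67 mM, k3 = 0.894 h⁻¹)
    starting material + free catalyst → catalyst intermediate A (k4 = 696 L mol⁻¹ h⁻¹, Ea4 = 68.0 kJ mol⁻¹)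
    (constants at 90 °C)

- product is meant together with its crystals
- solid, in amounts per volume of the solution: crystals
- the list of constants is for 90 °C, to be carried to other temperatures by the activation energies

* the flask that comes out highest in amount of product, in percent of the starting material charged, or "all alike" when all lie within 1.5 percentage points (epsilon / gamma / beta / all alike)
* product at the end, in percent of the starting material charged, epsilon
* product at the end, in percent of the starting material charged, gamma
* product at the end, in percent of the starting material charged, beta

Product is counted together with its crystals, and the crystals feed nothing back into the cycle, so we drop them .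

We climb the ladder in gamma, whose constants stand as listed. On the lowest rung, a lap through catalyst intermediates A and B takes 0.0274 h. That is far shorter than the run, so we let the intermediates follow the free catalyst without lag.

On the next rung, free catalyst waits 0.0575 h for starting material at the full charge, twice the lap. Lap and wait stand in series, and the wait grows as starting material thins.

Let a be the fraction of the charge left and x the fraction taken. Integrating the rate in closed form gives the clock: t = ts·x − tc·ln a.

Here ts is the saturation time, the lap times the starting material per catalyst, 2.74 h in gamma. And tc is the capture time, one over the rate constant of binding times the catalyst charged, 5.75 h in gamma. The term with tc is the pseudo-first-order part of the clock.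

Carrying the constants by their activation energies and solving the clock at the end of the run gives:

| flask | tc | ts | x at the end |
|---|---|---|---|
| epsilon | 1.35 h | 0.275 h | 98.6% |
| gamma | 5.75 h | 2.74 h | 54.4% |
| beta | 30.4 h | 38.5 h | 8.55% |

The quantity we carry is the half-time, the clock's reading when half of the charge is taken, tc·ln(2) + ts/2: 1.07 h in epsilon, 5.35 h in gamma and 40.3 h in beta. Gamma's lies just inside the run, and beta's lies beyond it.

The clock counts starting material taken, and the catalyst can hold up to 1.00% of the charge. In beta, near the start, the bound share of the catalyst is ts/(ts + tc), so we take off that hold and reckon 7.99% product. Epsilon comes highest.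

The forecast names epsilon, with 98.5%, 54.2% and 8.2% for epsilon, gamma and beta, its beta figure above ours, and it expects “turnover run nearly to completion” in the hottest flask.

The simulation gives 98.6%, 54.2% and 8.22%, with epsilon highest.

Now take the neighbour, epsilon's flask with 0.062 mM of free catalyst instead of 0.25 mM. Both clock times go as the inverse of the catalyst charged, so tc becomes 5.43 h and ts becomes 1.11 h. The half-time moves from 1.07 h to 4.32 h, still inside the run. Solving the clock gives 62.3% taken. The neighbour ends with 62.4% product and 37.6% of the starting material left.

(The constants were chosen freely; the rest is arithmetic.)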